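**Early split.** J comes up within the first hours of both earlier runs and then wastes away, while G moves far less. You want J's share of what became J, G or Z in dawn, dusk, summer and winter.

| flask | D | Q | E | temperature | remark | time |
|---|---|---|---|---|---|---|
| south-east | 0.034 M | 2 equiv | 0.050 M | 120 °C | run made earlier |  |
| south | 0.075 M | 2 equiv | 0.050 M | 142 °C | run made earlier |  |
| dawn | 0.050 M | 2.00 equiv | 0.0500 M | 110 °C |  | 25 h |
| dusk | 0.050 M | 2.00 equiv | 0.0500 M | 130 °C |  | 25 h |
| summer | 0.050 M | 2.00 equiv | 0.0500 M |  | at 110 °C until 8.0 h, from then on at 150 °C | 25 h |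
| winter | 0.050 M | 2.00 equiv | 0.0500 M | 150 °C |  | 25 h |

- south-east (time / h: J / %, G / %): 2.50: 14.1, 8.2; 5.00: 12.1, 8.6; 6.00: 11.6, 10.0; 10.0: 8.1, 9.1; 12.0: 6.4, 8.4; 15.0: 4.4, 7.6
- south (time / h: J / %, G / %): 0.250: 11.3, 9.2; 0.833: 11.9, 10.6; 1.50: 5.1, 14.4; 2.00: 6.0, 12.9; 3.00: 3.5, 12.6; 4.00: 1.3, 11.4; 5.00: 0.6, 10.6

(standard deviation of a reading: 1 percentage point)

- percent here means D units held: one Z counts as two

1. the flask that comes out highest in share of J in all that became J or G or Z, or "all alike" when all lie within 1.5 percentage points (dawn / dusk / summer / winter / all alike)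
2. share of J in all that became J or G or Z, dawn
3. share of J in all that became J or G or Z, dusk
4. share of J in all that became J or G or Z, summer
5. share of J in all that became J or G or Z, winter

The first south-east reading gives J over G as 1.72, which I also take for dawn. J's decay reads 0.0932 h⁻¹ at 120 °C and 0.717 h⁻¹ at 142 °C. Both are readings with a scatter of 1 percentage point, and the two runs differ in the D charge as well as in temperature. Treating temperature as the one difference, a straight line of ln rate against temperature gives me 0.0368 h⁻¹ at 110 °C.

**The balance.** The charge of D equals free D plus J, G and Z, so the share divides J by the D that reacted, not by the charge. I hold G fixed and set it to one. I assume each J lost takes a fresh D into one Z, which counts as two. The share is then J kept, over J kept plus G plus two units for each J lost.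

**The curve.** For dawn I start the clock at 2.50 h, with the share at 63.2%. It first falls by 0.0380 h⁻¹ as a fraction per hour. By this reckoning Z passes J at 13.5 h, with the share at 34.8%. By the same reckoning G passes J at 17.2 h, with the share at 29.1%. At 25 h a fraction 0.436 of J is kept, so the reacted-D share is 20.3%, still sinking towards zero.

**The others.** On the same line J in dusk decays at 0.236 h⁻¹, which with the same split gives me 0.193%. On that line summer spends 25.6 J lifetimes at 150 °C, so I expect hardly any of its J to be kept. Winter is at 150 °C from the start, and I commit to dawn.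

**The forecast.** It names dawn, with 7% for dawn, 0.05% for dusk, 0% for summer and 0% for winter. For dawn it says: “assume conversion is nearly complete”. Its dawn number differs from my 20.3%.

**The result.** Dawn comes out highest at 23.8%, with dusk at 0.288%, summer at 0.0454% and winter at 0.0514%.

    D + J → Z (k = 0.910 L mol⁻¹ h⁻¹, Ea = 84.0 kJ mol⁻¹)
    D + Q ⇌ G (K = 730 L mol⁻¹, k = 0.550 L mol⁻¹ h⁻¹, Ea = 95.0 kJ mol⁻¹, ΔH = −58.0 kJ mol⁻¹)
    Q → X (k = 0.180 h⁻¹, Ea = 128 kJ mol⁻¹)
    D + Q ⇌ J (K = 61.0 L mol⁻¹, k = 1.30 L mol⁻¹ h⁻¹, Ea = 72.0 kJ mol⁻¹, ΔH = −42.0 kJ mol⁻¹)
    Q + E → L (k = 2.50 L mol⁻¹ h⁻¹, Ea = 84.0 kJ mol⁻¹)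
    (constants at 110 °C)

**Q against D.** Dawn's Q half-life on the path to X is 3.9 h at 25.0 h, shorter than D's half-life by the forward step to J alone, 12 h at 2.29 h. At 25.0 h dawn's Q, first to run out and so the limiting reagent although charged at 2.00 equiv, stands at 0.533% of its own charge, with 54.6% of the D charged still free and 45.4% reacted. My 20.3% holds no term for the D charge, so it stands unchanged for a flask like dawn with 0.20 M of D, and that flask gives 22.5%, with 9.95% of its D left.

All runs are simulated with constants of no real substance, and the scatter is random.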